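**Retrosynthetic overview**

1. The five phenols are unmasked last from benzyl ethers; before that the biaryl bond between chroman C8 and C8 of the apigenin unit is cut (Suzuki coupling of chroman-8-boronate 13 with 8-iodoflavone 17).
2. The pyranone ring of flavone unit 1 comes from chroman ester 8 and acetophenone 10 (Claisen condensation, cyclodehydration); that of flavone unit 2 comes from iodoacetophenone 14 and aldehyde 15 (chalcone, oxidative cyclisation).
3. The dihydropyran ring of the chroman is opened at C2–C3 and C4–C4a: both bonds are made together by a photoredox decarboxylative radical (4+2) annulation of the N-acyloxyphthalimide of an α-aryloxyisobutyric acid with phenyl vinyl sulfone. The sulfonyl group is only an activator and is removed with SmI2.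
4. Enabling feature: the O1–C2(CH3)2 unit of the chroman, a tertiary carbon on the aryl ether oxygen whose radical is released from ArO–C(CH3)2–CO2H, together with a single free ortho C–H (future C4a) on the benzo ring; the other ortho carbon (future C8) carries bromine, which later becomes the biaryl bond.
5. Order of ring formation: dihydropyran ring of the chroman, then pyranone ring of flavone unit 1, pyranone ring of flavone unit 2 (separate branch), then biaryl union.

Key step: step 4

Remark: the target has no stereocentre. The only stereocentre on the route (C4 of sulfone 7) is formed as a racemate and is deleted in step 5.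

**Route**

Step 1
Reactants: 1 methyl 3-bromo-4-hydroxybenzoate; 2 tert-butyl 2-bromo-2-methylpropanoate
Product: 3 methyl 3-bromo-4-[(1-tert-butoxy-2-methyl-1-oxopropan-2-yl)oxy]benzoate
Conditions: Cs2CO3, 2 (3 equiv), DMF, 70 °C
Reagents that add atoms: none
Why: Williamson-type O-alkylation in which the caesium phenoxide of 1 displaces bromide from the tertiary α-bromo ester (the fibrate ether synthesis), the excess of 2 compensating for competing elimination to the methacrylate.

Step 2
Reactants: 3 methyl 3-bromo-4-[(1-tert-butoxy-2-methyl-1-oxopropan-2-yl)oxy]benzoate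
Product: 4 2-[2-bromo-4-(methoxycarbonyl)phenoxy]-2-methylpropanoic acid
Conditions: TFA, CH2Cl2, rt
Reagents that add atoms: none
Why: Acidolysis of the tert-butyl ester (loss of isobutene) should leave the methyl benzoate, the aryl bromide and the tertiary aryl ether untouched, the ether being deactivated towards ionisation by the adjacent carboxyl group.

Step 3
Reactants: 4 2-[2-bromo-4-(methoxycarbonyl)phenoxy]-2-methylpropanoic acid
Product: 5 methyl 3-bromo-4-({1-[(1,3-dioxoisoindolin-2-yl)oxy]-2-methyl-1-oxopropan-2-yl}oxy)benzoate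
Conditions: N-hydroxyphthalimide, DIC, DMAP (cat.), CH2Cl2, 0 °C to rt
Reagents that add atoms: N-hydroxyphthalimide O=C1c2ccccc2C(=O)N1O
Why: Steglich-type carbodiimide esterification converts the hindered acid into the redox-active N-acyloxyphthalimide, the standard preparation of such esters.

Step 4
Reactants: 5 methyl 3-bromo-4-({1-[(1,3-dioxoisoindolin-2-yl)oxy]-2-methyl-1-oxopropan-2-yl}oxy)benzoate; 6 phenyl vinyl sulfone
Product: 7 methyl 8-bromo-2,2-dimethyl-4-(phenylsulfonyl)chroman-6-carboxylate (racemic)
Conditions: fac-Ir(ppy)3 (ppy = 2-phenylpyridinato, 1 mol %), 6 (3 equiv), degassed MeCN, blue LEDs (450 nm), rt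
Reagents that add atoms: none
Why: This is a photoredox decarboxylative radical (4+2) annulation of a redox-active ester of an α-aryloxy acid with an electron-poor alkene, a known chroman-forming reaction type; excited trivalent iridium reduces 5, which loses phthalimide anion and CO2 to give the tertiary α-aryloxy radical at the future C2. This nucleophilic radical adds to the CH2 terminus of 6 (Giese addition, C2–C3 bond), and the electrophilic α-sulfonyl radical so formed at C4 attacks the ortho carbon of the aryl ether (C4–C4a bond) in a 6-exo-trig-type homolytic aromatic substitution that closes the dihydropyran ring; tetravalent iridium then oxidises the cyclohexadienyl radical and phthalimide anion removes the proton, so the cycle is redox-neutral. Regioselectivity is secured by the substrate, because bromine occupies the other ortho carbon and only one ortho C–H is free, while the gem-dimethyl group favours the folded conformer needed for closure. Chemoselectivity rests on polarity matching (nucleophilic radical to acceptor alkene, electrophilic radical to arene) and on the aryl bromide and the benzoate lying beyond the reducing power of the catalyst. The C4 stereocentre is formed racemic without control, which is of no consequence because step 5 removes it.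

Step 5
Reactants: 7 methyl 8-bromo-2,2-dimethyl-4-(phenylsulfonyl)chroman-6-carboxylate (racemic)
Product: 8 methyl 8-bromo-2,2-dimethylchroman-6-carboxylate
Conditions: SmI2 (4 equiv), HMPA, MeOH, THF, −78 °C, short reaction time
Reagents that add atoms: none
Why: Reductive desulfonylation, in which electron transfer from divalent samarium (activated by HMPA) cleaves the benzylic C–S bond at a temperature at which the aryl bromide and the methyl benzoate should not be reduced, and protonation by MeOH gives the C4 methylene.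

Step 6
Reactants: 9 2',4',6'-trihydroxyacetophenone
Product: 10 1-[2,4-bis(benzyloxy)-6-hydroxyphenyl]ethanone
Conditions: BnBr (2.1 equiv), K2CO3, DMF, rt to 50 °C
Reagents that add atoms: benzyl bromide BrCc1ccccc1
Why: Williamson benzylation in which, with two equivalents of benzyl bromide, one hydroxyl should stay free because it is hydrogen-bonded to the acetyl carbonyl.

Step 7
Reactants: 8 methyl 8-bromo-2,2-dimethylchroman-6-carboxylate; 10 1-[2,4-bis(benzyloxy)-6-hydroxyphenyl]ethanone
Product: 12 5,7-bis(benzyloxy)-2-(8-bromo-2,2-dimethylchroman-6-yl)-4H-chromen-4-one, via 1,3-diketone 11 (not isolated)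
Conditions: LiHMDS (3.5 equiv), THF, −78 °C to rt, aq. HCl work-up; then p-TsOH·H2O (cat.), toluene, 100 °C
Reagents that add atoms: none
Why: Crossed Claisen condensation of the lithium dianion of 10 with ester 8 (the direct variant of the Baker–Venkataraman route) gives the 1,3-diketone, whose free ortho-hydroxyl closes onto the aroyl carbonyl under acid with loss of water (cyclodehydration) to give the flavone.

Step 8
Reactants: 12 5,7-bis(benzyloxy)-2-(8-bromo-2,2-dimethylchroman-6-yl)-4H-chromen-4-one
Product: 13 5,7-bis(benzyloxy)-2-[2,2-dimethyl-8-(4,4,5,5-tetramethyl-1,3,2-dioxaborolan-2-yl)chroman-6-yl]-4H-chromen-4-one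
Conditions: B2pin2, Pd(dppf)Cl2 (5 mol %), KOAc, 1,4-dioxane, 90 °C
Reagents that add atoms: bis(pinacolato)diboron CC1(C)OB(OC1(C)C)B1OC(C)(C)C(C)(C)O1
Why: Miyaura borylation, in which zerovalent palladium inserts into the C–Br bond and acetate-assisted transmetalation with the diboron reagent delivers the arylboronate while the flavone and benzyl ethers stay inert.

Step 9
Reactants: 10 1-[2,4-bis(benzyloxy)-6-hydroxyphenyl]ethanone
Product: 14 1-[4,6-bis(benzyloxy)-2-hydroxy-3-iodophenyl]ethanone
Conditions: N-iodosuccinimide (1.05 equiv), TFA (cat.), MeCN, 0 °C to rt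
Reagents that add atoms: N-iodosuccinimide O=C1CCC(=O)N1I
Why: Electrophilic aromatic iodination, in which C3 (ortho to the free hydroxyl, para to a benzyloxy group) should be attacked in preference to C5, which is crowded between two benzyloxy groups, and one equivalent of reagent limits the reaction to mono-iodination.

Step 10
Reactants: 14 1-[4,6-bis(benzyloxy)-2-hydroxy-3-iodophenyl]ethanone; 15 4-(benzyloxy)benzaldehyde
Product: 16 (E)-1-[4,6-bis(benzyloxy)-2-hydroxy-3-iodophenyl]-3-[4-(benzyloxy)phenyl]prop-2-en-1-one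
Conditions: KOH (50 % aq.), EtOH/THF, rt
Reagents that add atoms: none
Why: Claisen–Schmidt aldol condensation, whose E1cB dehydration gives the thermodynamically favoured (E)-enone.

Step 11
Reactants: 16 (E)-1-[4,6-bis(benzyloxy)-2-hydroxy-3-iodophenyl]-3-[4-(benzyloxy)phenyl]prop-2-en-1-one
Product: 17 5,7-bis(benzyloxy)-2-[4-(benzyloxy)phenyl]-8-iodo-4H-chromen-4-one
Conditions: I2 (10 mol %), DMSO, 130 °C
Reagents that add atoms: none
Why: Iodine-catalysed oxidative cyclisation of a 2'-hydroxychalcone in DMSO (oxa-Michael closure by the only free hydroxyl, which is flanked by the iodine, then dehydrogenation with DMSO as terminal oxidant) should place the iodine at C8 of the flavone.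

Step 12
Reactants: 13 5,7-bis(benzyloxy)-2-[2,2-dimethyl-8-(4,4,5,5-tetramethyl-1,3,2-dioxaborolan-2-yl)chroman-6-yl]-4H-chromen-4-one; 17 5,7-bis(benzyloxy)-2-[4-(benzyloxy)phenyl]-8-iodo-4H-chromen-4-one
Product: 18 5,7-bis(benzyloxy)-8-[6-(5,7-bis(benzyloxy)-4-oxo-4H-chromen-2-yl)-2,2-dimethylchroman-8-yl]-2-[4-(benzyloxy)phenyl]-4H-chromen-4-one
Conditions: Pd(OAc)2 (5 mol %), SPhos (10 mol %), K3PO4, 1,4-dioxane/H2O, 90 °C
Reagents that add atoms: none
Why: Suzuki–Miyaura cross-coupling, in which the bulky electron-rich biarylphosphine supports oxidative addition of zerovalent palladium into the hindered C8–I bond and reductive elimination to the tri-ortho-substituted biaryl, as in known couplings of 8-iodoflavones with ortho-alkoxy arylboronates.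

Step 13
Reactants: 18 5,7-bis(benzyloxy)-8-[6-(5,7-bis(benzyloxy)-4-oxo-4H-chromen-2-yl)-2,2-dimethylchroman-8-yl]-2-[4-(benzyloxy)phenyl]-4H-chromen-4-one
Product: 19 8-[6-(5,7-dihydroxy-4-oxo-4H-chromen-2-yl)-2,2-dimethylchroman-8-yl]-5,7-dihydroxy-2-(4-hydroxyphenyl)-4H-chromen-4-one
Conditions: H2 (1 atm), 10 % Pd/C, THF/MeOH, rt
Reagents that add atoms: none
Why: Catalytic hydrogenolysis of the five benzyl ethers, under which the chromone C2=C3 bonds (vinylogous esters) and the saturated chroman should not be reduced at 1 atm and room temperature.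

**Compound list**

1 | methyl 3-bromo-4-hydroxybenzoate | COC(=O)c1ccc(O)c(Br)c1 | starting material
2 | tert-butyl 2-bromo-2-methylpropanoate | CC(C)(Br)C(=O)OC(C)(C)C | starting material
3 | methyl 3-bromo-4-[(1-tert-butoxy-2-methyl-1-oxopropan-2-yl)oxy]benzoate | COC(=O)c1ccc(OC(C)(C)C(=O)OC(C)(C)C)c(Br)c1 | intermediate
4 | 2-[2-bromo-4-(methoxycarbonyl)phenoxy]-2-methylpropanoic acid | COC(=O)c1ccc(OC(C)(C)C(=O)O)c(Br)c1 | intermediate
5 | methyl 3-bromo-4-({1-[(1,3-dioxoisoindolin-2-yl)oxy]-2-methyl-1-oxopropan-2-yl}oxy)benzoate | COC(=O)c1ccc(OC(C)(C)C(=O)ON2C(=O)c3ccccc3C2=O)c(Br)c1 | intermediate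
6 | phenyl vinyl sulfone | C=CS(=O)(=O)c1ccccc1 | starting material
7 | methyl 8-bromo-2,2-dimethyl-4-(phenylsulfonyl)chroman-6-carboxylate (racemic) | COC(=O)c1cc(Br)c2OC(C)(C)CC(c2c1)S(=O)(=O)c1ccccc1 | intermediate
8 | methyl 8-bromo-2,2-dimethylchroman-6-carboxylate | COC(=O)c1cc(Br)c2OC(C)(C)CCc2c1 | intermediate
9 | 2',4',6'-trihydroxyacetophenone | CC(=O)c1c(O)cc(O)cc1O | starting material
10 | 1-[2,4-bis(benzyloxy)-6-hydroxyphenyl]ethanone | CC(=O)c1c(O)cc(OCc2ccccc2)cc1OCc1ccccc1 | intermediate
11 | 1-[2,4-bis(benzyloxy)-6-hydroxyphenyl]-3-(8-bromo-2,2-dimethylchroman-6-yl)propane-1,3-dione | O=C(CC(=O)c1cc(Br)c2OC(C)(C)CCc2c1)c1c(O)cc(OCc2ccccc2)cc1OCc1ccccc1 | intermediate (not isolated)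
12 | 5,7-bis(benzyloxy)-2-(8-bromo-2,2-dimethylchroman-6-yl)-4H-chromen-4-one | O=c1cc(-c2cc(Br)c3OC(C)(C)CCc3c2)oc2cc(OCc3ccccc3)cc(OCc3ccccc3)c12 | intermediate
13 | 5,7-bis(benzyloxy)-2-[2,2-dimethyl-8-(4,4,5,5-tetramethyl-1,3,2-dioxaborolan-2-yl)chroman-6-yl]-4H-chromen-4-one | O=c1cc(-c2cc(B3OC(C)(C)C(C)(C)O3)c3OC(C)(C)CCc3c2)oc2cc(OCc3ccccc3)cc(OCc3ccccc3)c12 | intermediate
14 | 1-[4,6-bis(benzyloxy)-2-hydroxy-3-iodophenyl]ethanone | CC(=O)c1c(O)c(I)c(OCc2ccccc2)cc1OCc1ccccc1 | intermediate
15 | 4-(benzyloxy)benzaldehyde | O=Cc1ccc(OCc2ccccc2)cc1 | starting material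
16 | (E)-1-[4,6-bis(benzyloxy)-2-hydroxy-3-iodophenyl]-3-[4-(benzyloxy)phenyl]prop-2-en-1-one | O=C(/C=C/c1ccc(OCc2ccccc2)cc1)c1c(O)c(I)c(OCc2ccccc2)cc1OCc1ccccc1 | intermediate
17 | 5,7-bis(benzyloxy)-2-[4-(benzyloxy)phenyl]-8-iodo-4H-chromen-4-one | O=c1cc(-c2ccc(OCc3ccccc3)cc2)oc2c(I)c(OCc3ccccc3)cc(OCc3ccccc3)c12 | intermediate
18 | 5,7-bis(benzyloxy)-8-[6-(5,7-bis(benzyloxy)-4-oxo-4H-chromen-2-yl)-2,2-dimethylchroman-8-yl]-2-[4-(benzyloxy)phenyl]-4H-chromen-4-one | O=c1cc(-c2cc(-c3c(OCc4ccccc4)cc(OCc4ccccc4)c4c(=O)cc(-c5ccc(OCc6ccccc6)cc5)oc34)c3OC(C)(C)CCc3c2)oc2cc(OCc3ccccc3)cc(OCc3ccccc3)c12 | intermediate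
19 | 8-[6-(5,7-dihydroxy-4-oxo-4H-chromen-2-yl)-2,2-dimethylchroman-8-yl]-5,7-dihydroxy-2-(4-hydroxyphenyl)-4H-chromen-4-one | CC1(C)CCc2cc(-c3cc(=O)c4c(O)cc(O)cc4o3)cc(-c3c(O)cc(O)c4c(=O)cc(-c5ccc(O)cc5)oc34)c2O1 | target

**Summary**

Total step count: 13. Longest linear sequence: 9 steps (steps 1, 2, 3, 4, 5, 7, 8, 12, 13).

**Steps most likely to fail**

Step 4 (key step). The sulfonyl-stabilised adduct radical may be reduced or capture a hydrogen atom before it closes onto the ring, it may telomerise with a second molecule of the vinyl sulfone, or closure may occur at the bromine-bearing ortho carbon with expulsion of bromine. The fallback sets out from 1 and comes back at 8 by the classical chromene route. Phenol 1 would be O-alkylated with 3-chloro-3-methylbut-1-yne (K2CO3, KI cat., acetone, reflux) to give methyl 3-bromo-4-[(2-methylbut-3-yn-2-yl)oxy]benzoate F1. Heating F1 in N,N-diethylaniline at about 190 °C should trigger the aryl propargyl ether Claisen rearrangement, 1,5-hydrogen shift and 6π-electrocyclisation at the only free ortho carbon, giving methyl 8-bromo-2,2-dimethyl-2H-chromene-6-carboxylate F2. Hydrogenation of the C3=C4 bond of F2 with H2 and RhCl(PPh3)3, which spares the aryl bromide, should give 8.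

Step 5. Electron transfer to the C–Br bond may compete with C–S cleavage and cause loss of bromine, or the cleavage may stop short. The fallback sets out from 5 and comes back at 8 with a carboxyl group in place of the sulfonyl group as the activator. The annulation of step 4 would be run with tert-butyl acrylate in place of 6, which should give 4-tert-butyl 6-methyl 8-bromo-2,2-dimethylchroman-4,6-dicarboxylate F3 (racemic). TFA in CH2Cl2 would free 8-bromo-6-(methoxycarbonyl)-2,2-dimethylchroman-4-carboxylic acid F4 (racemic). Photoredox hydrodecarboxylation of this benzylic acid (9-mesityl-10-methylacridinium tetrafluoroborate cat., diphenyl disulfide cat., 2,6-lutidine, trifluoroethanol, blue LEDs) should then give 8 without any reducing metal.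

Step 12. Oxidative addition and transmetalation at two hindered, poorly soluble flavone partners may be slow, so that protodeboronation of the boronate and hydrodeiodination of the iodide take over. The fallback sets out from 13 and comes back at 18 by making the biaryl bond on a smaller electrophile and closing flavone unit 2 afterwards. Suzuki coupling of 13 with iodoacetophenone 14 (Pd(dppf)Cl2, K3PO4, dioxane/H2O) should give 2-[8-(3-acetyl-4,6-bis(benzyloxy)-2-hydroxyphenyl)-2,2-dimethylchroman-6-yl]-5,7-bis(benzyloxy)-4H-chromen-4-one F5. Claisen–Schmidt condensation of F5 with aldehyde 15 (KOH, EtOH/THF, rt) should give the (E)-chalcone F6, and I2 (cat.) in DMSO at 130 °C should close the second pyranone ring to give 18.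

**Further compounds**

F1 | step 4 | methyl 3-bromo-4-[(2-methylbut-3-yn-2-yl)oxy]benzoate | COC(=O)c1ccc(OC(C)(C)C#C)c(Br)c1
F2 | step 4 | methyl 8-bromo-2,2-dimethyl-2H-chromene-6-carboxylate | COC(=O)c1cc(Br)c2OC(C)(C)C=Cc2c1
F3 | step 5 | 4-tert-butyl 6-methyl 8-bromo-2,2-dimethylchroman-4,6-dicarboxylate (racemic) | COC(=O)c1cc(Br)c2OC(C)(C)CC(c2c1)C(=O)OC(C)(C)C
F4 | step 5 | 8-bromo-6-(methoxycarbonyl)-2,2-dimethylchroman-4-carboxylic acid (racemic) | COC(=O)c1cc(Br)c2OC(C)(C)CC(c2c1)C(=O)O
F5 | step 12 | 2-[8-(3-acetyl-4,6-bis(benzyloxy)-2-hydroxyphenyl)-2,2-dimethylchroman-6-yl]-5,7-bis(benzyloxy)-4H-chromen-4-one | CC(=O)c1c(O)c(-c2cc(-c3cc(=O)c4c(OCc5ccccc5)cc(OCc5ccccc5)cc4o3)cc3CCC(C)(C)Oc23)c(OCc2ccccc2)cc1OCc1ccccc1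
F6 | step 12 | (E)-1-{4,6-bis(benzyloxy)-3-[6-(5,7-bis(benzyloxy)-4-oxo-4H-chromen-2-yl)-2,2-dimethylchroman-8-yl]-2-hydroxyphenyl}-3-[4-(benzyloxy)phenyl]prop-2-en-1-one | O=C(/C=C/c1ccc(OCc2ccccc2)cc1)c1c(O)c(-c2cc(-c3cc(=O)c4c(OCc5ccccc5)cc(OCc5ccccc5)cc4o3)cc3CCC(C)(C)Oc23)c(OCc2ccccc2)cc1OCc1ccccc1
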